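**Plan**

- Retrosynthesis: the two S–O bonds at O3 and O4' are cut first, then O1–C2 of ring C, and last C4a–C4 and C4–C3 in one operation.
- The last cut rests on C4. It is a single carbonyl carbon between ring A carbon C4a and the oxygen-bearing C3, so it can be supplied as CO between a ring A aryl iodide and the enolate of a ring B alpha-alkoxy acetophenone.
- Forward: rings A and B are bought, the C15 chain is joined in step 7, ring C closes in step 8 by O1–C2 cyclodehydration, and sulfation and hydrogenolysis follow.
- Site selectivity comes from the protecting groups. MOM sits on O1, O3 and O4' and is released by one acid treatment; benzyl sits on O5, O7 and O3' and is kept until after sulfation.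
- Stereochemistry: the target has no stereocentre. C3 of diketone 11 is racemic and labile, and it becomes sp2 in step 8.

Key step: step 7

Assumption: the target is drawn as the free bis(hydrogen sulfate). Such acids hydrolyse themselves, so the bis(triethylammonium) salt is the form carried and stored, and the protons are put on only in the last operation.

Remark: flavone numbering (O1, C2, C3, C4, C4a, C5 to C8, primes for ring B) is also used for the open-chain compounds. 3,5-Bis(benzyloxy)phenol is taken as a catalogue compound.

**Step 1**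
Reactants: 1 3,5-bis(benzyloxy)phenol
Product: 2 3,5-bis(benzyloxy)-2-iodophenol
Conditions: NIS (1.0 equiv), CH2Cl2, −40 to 0 °C, dark
Reagents that add atoms: N-iodosuccinimide, O=C1CCC(=O)N1I
Why: Electrophilic aromatic iodination of a strongly activated phenol; in a non-polar solvent NIS is guided by a hydrogen bond to the OH, and C2 (between OH and one benzyloxy group) is less crowded than C4 (between two benzyloxy groups), so the ortho iodide should dominate, while one equivalent of reagent limits di-iodination.

**Step 2**
Reactants: 2 3,5-bis(benzyloxy)-2-iodophenol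
Product: 3 1,5-bis(benzyloxy)-2-iodo-3-(methoxymethoxy)benzene
Conditions: MOMCl, i-Pr2NEt, CH2Cl2, 0 °C to rt
Reagents that add atoms: chloromethyl methyl ether (MOMCl), COCCl
Why: O-alkylation of the phenol to the MOM acetal under amine base leaves the iodide and the benzyl ethers untouched and marks the oxygen that will become O1 as the only acid-labile one on ring A.

**Step 3**
Reactants: 4 3,4-dihydroxyacetophenone
Product: 5 1-[3-hydroxy-4-(methoxymethoxy)phenyl]ethanone
Conditions: MOMCl (1.05 equiv), K2CO3 (1.1 equiv), acetone, 0 °C to rt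
Reagents that add atoms: chloromethyl methyl ether (MOMCl), COCCl
Why: Regioselective O-alkylation; the 4-OH is conjugated with the para acetyl group and is the more acidic phenol, so one equivalent of weak base should form mainly the 4-phenoxide, which is trapped by one equivalent of MOMCl.

**Step 4**
Reactants: 5 1-[3-hydroxy-4-(methoxymethoxy)phenyl]ethanone
Product: 6 1-[3-(benzyloxy)-4-(methoxymethoxy)phenyl]ethanone
Conditions: BnBr, K2CO3, DMF, rt to 50 °C
Reagents that add atoms: benzyl bromide, BrCc1ccccc1
Why: Williamson ether synthesis on the one remaining phenol; the MOM acetal and the methyl ketone are stable to carbonate base.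

**Step 5**
Reactants: 6 1-[3-(benzyloxy)-4-(methoxymethoxy)phenyl]ethanone
Product: 9 1-[3-(benzyloxy)-4-(methoxymethoxy)phenyl]-2-hydroxyethanone, via trimethylsilyl enol ether 7 (not isolated), via alpha-silyloxy ketone 8 (not isolated)
Conditions: LiN(SiMe3)2, Me3SiCl, THF, −78 °C; solvent change, mCPBA, CH2Cl2, −20 to 0 °C; citric acid (cat.), MeOH, rt
Reagents that add atoms: mCPBA (3-chloroperoxybenzoic acid), O=C(OO)c1cccc(Cl)c1; chlorotrimethylsilane, C[Si](C)(C)Cl (its silicon is carried by 7 and 8 only)
Why: Rubottom oxidation; the only possible enolate is silylated on oxygen, the peracid epoxidises the electron-rich enol ether much faster than it attacks the aryl ketone or the arene, silyl migration opens the epoxide, and mild methanolysis removes silicon without touching the aryl MOM acetal.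

**Step 6**
Reactants: 9 1-[3-(benzyloxy)-4-(methoxymethoxy)phenyl]-2-hydroxyethanone
Product: 10 1-[3-(benzyloxy)-4-(methoxymethoxy)phenyl]-2-(methoxymethoxy)ethanone
Conditions: MOMCl, i-Pr2NEt, CH2Cl2, 0 °C to rt
Reagents that add atoms: chloromethyl methyl ether (MOMCl), COCCl
Why: Standard MOM protection of a primary alcohol under a hindered amine base, too weak to cause aldol or ketol isomerisation, gives the future O3 the same acid-labile mask as O1 and O4'.

**Step 7**
Reactants: 3 1,5-bis(benzyloxy)-2-iodo-3-(methoxymethoxy)benzene; 10 1-[3-(benzyloxy)-4-(methoxymethoxy)phenyl]-2-(methoxymethoxy)ethanone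
Product: 11 1-[3-(benzyloxy)-4-(methoxymethoxy)phenyl]-3-[2,4-bis(benzyloxy)-6-(methoxymethoxy)phenyl]-2-(methoxymethoxy)propane-1,3-dione (racemic)
Conditions: CO (1–2 bar), Pd(OAc)2 (5 mol%), 1,3-bis(diphenylphosphino)propane (6 mol%), MgCl2, Et3N, 1,4-dioxane, 80 °C; aq. citric acid work-up
Reagents that add atoms: carbon monoxide, [C-]#[O+]
Why: Zerovalent palladium, formed in the flask from Pd(OAc)2 and the bisphosphine, inserts into the C–I bond of 3, the donor-rich aryl group migrates to bound CO (making C4a–C4 and easing the crowding between the metal and the two ortho alkoxy groups), and the acyl complex of divalent palladium takes up at carbon the magnesium enolate that MgCl2 and Et3N generate from 10, so that reductive elimination makes C4–C3. The closest known reaction type is the palladium-catalysed carbonylative alpha-arylation of aryl alkyl ketones with aryl iodides to 1,3-diketones under soft enolisation. The step closes no ring, and its one new centre, C3, arises racemic, equilibrates by enolisation and needs no control because step 8 flattens it. Carbonylation must beat direct alpha-arylation, which the CO atmosphere and the hindered, electron-rich aryl group (fast migration to CO, slow aryl–enolate elimination) should secure. C-acylation must beat O-acylation, which is favoured because magnesium is chelated between the enolate oxygen and the alpha MOM oxygen and because the product is drained off as its magnesium diketonate, a form also shielded from retro-Claisen cleavage. Ketone 10 has a single enolisable position, and the MOM and benzyl ethers are inert to the amine base.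

**Step 8**
Reactants: 11 1-[3-(benzyloxy)-4-(methoxymethoxy)phenyl]-3-[2,4-bis(benzyloxy)-6-(methoxymethoxy)phenyl]-2-(methoxymethoxy)propane-1,3-dione
Product: 14 5,7,3'-tri-O-benzylquercetin, via ring-open bisphenol diketone 12 (not isolated), via 3-O-MOM flavone 13 (not isolated)
Conditions: conc. HCl (catalytic to a few equiv), MeOH–THF 1:1, 55 °C, argon
Reagents that add atoms: none
Why: Acid-catalysed acetal methanolysis followed by cyclodehydration, as in the last stage of a Baker–Venkataraman flavone synthesis; the aryl MOM groups should fall first, the freed ring A phenol adds 6-exo-trig to the ring B ketone (O1–C2), loss of water from the hemiketal creates C2=C3, the 3-O-MOM group is cleaved last, and benzyl aryl ethers are stable to dilute methanolic HCl.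

**Step 9**
Reactants: 14 5,7,3'-tri-O-benzylquercetin
Product: 15 bis(triethylammonium) 5,7,3'-tri-O-benzylquercetin 3,4'-bissulfate
Conditions: SO3·NEt3 (excess), N,N-dimethylacetamide, 65 °C; Sephadex LH-20 or C18 chromatography
Reagents that add atoms: sulfur trioxide–triethylamine complex, CC[N+](CC)(CC)S(=O)(=O)[O-]
Why: O-sulfation with an amine–sulfur trioxide complex; 14 has only the 3-OH and 4'-OH free, so excess reagent and warming can force the hydrogen-bonded 3-OH without any risk of over-sulfation, and the products remain stable ammonium salts.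

**Step 10**
Reactants: 15 bis(triethylammonium) 5,7,3'-tri-O-benzylquercetin 3,4'-bissulfate
Product: 17 quercetin 3,4'-bissulfate, via bis(triethylammonium) quercetin 3,4'-bissulfate 16 (not isolated)
Conditions: H2 (1 atm), 10% Pd/C, MeOH–THF, rt; filter; sulfonic acid cation-exchange resin (H+ form), H2O, 0–5 °C, immediate freeze-drying
Reagents that add atoms: none
Why: Catalytic hydrogenolysis of benzyl aryl ethers leaves aryl sulfate salts and the conjugated C2=C3 bond of the chromone alone at ambient pressure, and a short, cold cation exchange replaces triethylammonium by protons before self-hydrolysis of the acid can set in.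

**Compound list**

1 | 3,5-bis(benzyloxy)phenol | Oc1cc(OCc2ccccc2)cc(OCc2ccccc2)c1 | starting material
2 | 3,5-bis(benzyloxy)-2-iodophenol | Oc1cc(OCc2ccccc2)cc(OCc2ccccc2)c1I | intermediate
3 | 1,5-bis(benzyloxy)-2-iodo-3-(methoxymethoxy)benzene | Ic1c(OCOC)cc(OCc2ccccc2)cc1OCc1ccccc1 | intermediate
4 | 3,4-dihydroxyacetophenone | CC(=O)c1ccc(O)c(O)c1 | starting material
5 | 1-[3-hydroxy-4-(methoxymethoxy)phenyl]ethanone | CC(=O)c1ccc(OCOC)c(O)c1 | intermediate
6 | 1-[3-(benzyloxy)-4-(methoxymethoxy)phenyl]ethanone | CC(=O)c1ccc(OCOC)c(OCc2ccccc2)c1 | intermediate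
7 | {1-[3-(benzyloxy)-4-(methoxymethoxy)phenyl]ethenyl}oxy(trimethyl)silane, formed in the flask | C=C(O[Si](C)(C)C)c1ccc(OCOC)c(OCc2ccccc2)c1 | intermediate
8 | 1-[3-(benzyloxy)-4-(methoxymethoxy)phenyl]-2-[(trimethylsilyl)oxy]ethanone, formed in the flask | C[Si](C)(C)OCC(=O)c1ccc(OCOC)c(OCc2ccccc2)c1 | intermediate
9 | 1-[3-(benzyloxy)-4-(methoxymethoxy)phenyl]-2-hydroxyethanone | OCC(=O)c1ccc(OCOC)c(OCc2ccccc2)c1 | intermediate
10 | 1-[3-(benzyloxy)-4-(methoxymethoxy)phenyl]-2-(methoxymethoxy)ethanone | COCOCC(=O)c1ccc(OCOC)c(OCc2ccccc2)c1 | intermediate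
11 | 1-[3-(benzyloxy)-4-(methoxymethoxy)phenyl]-3-[2,4-bis(benzyloxy)-6-(methoxymethoxy)phenyl]-2-(methoxymethoxy)propane-1,3-dione, racemic and labile at C3, drawn without descriptor | O=C(c1c(OCOC)cc(OCc2ccccc2)cc1OCc1ccccc1)C(OCOC)C(=O)c1ccc(OCOC)c(OCc2ccccc2)c1 | intermediate
12 | 1-[3-(benzyloxy)-4-hydroxyphenyl]-3-[2,4-bis(benzyloxy)-6-hydroxyphenyl]-2-(methoxymethoxy)propane-1,3-dione, racemic, formed in the flask | O=C(c1c(O)cc(OCc2ccccc2)cc1OCc1ccccc1)C(OCOC)C(=O)c1ccc(O)c(OCc2ccccc2)c1 | intermediate
13 | 5,7-bis(benzyloxy)-2-[3-(benzyloxy)-4-hydroxyphenyl]-3-(methoxymethoxy)-4H-chromen-4-one, formed in the flask | O=c1c(OCOC)c(-c2ccc(O)c(OCc3ccccc3)c2)oc2cc(OCc3ccccc3)cc(OCc3ccccc3)c12 | intermediate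
14 | 5,7-bis(benzyloxy)-2-[3-(benzyloxy)-4-hydroxyphenyl]-3-hydroxy-4H-chromen-4-one (5,7,3'-tri-O-benzylquercetin) | O=c1c(O)c(-c2ccc(O)c(OCc3ccccc3)c2)oc2cc(OCc3ccccc3)cc(OCc3ccccc3)c12 | intermediate
15 | bis(triethylammonium) 5,7,3'-tri-O-benzylquercetin 3,4'-bissulfate | O=c1c(OS(=O)(=O)[O-])c(-c2ccc(OS(=O)(=O)[O-])c(OCc3ccccc3)c2)oc2cc(OCc3ccccc3)cc(OCc3ccccc3)c12.CC[NH+](CC)CC.CC[NH+](CC)CC | intermediate
16 | bis(triethylammonium) quercetin 3,4'-bissulfate, formed in the flask (storage form if isolated) | O=c1c(OS(=O)(=O)[O-])c(-c2ccc(OS(=O)(=O)[O-])c(O)c2)oc2cc(O)cc(O)c12.CC[NH+](CC)CC.CC[NH+](CC)CC | intermediate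
17 | quercetin 3,4'-bissulfate | O=c1c(OS(=O)(=O)O)c(-c2ccc(OS(=O)(=O)O)c(O)c2)oc2cc(O)cc(O)c12 | target

Total step count: 10.
Longest linear sequence: 8 (steps 3 to 10, from 3,4-dihydroxyacetophenone).

**Steps most likely to fail**

Step 7. Capture of the doubly ortho-substituted acylpalladium species may be too slow. Hydrodeiodination of 3, O-acylation of the enolate or retro-Claisen cleavage of the product could then take over. The fallback makes the same two bonds one after the other, with CO2 as the source of C4.
- It sets out from 3. Iodine–magnesium exchange (i-PrMgCl·LiCl, THF, −20 °C) and a CO2 quench should give 2,4-bis(benzyloxy)-6-(methoxymethoxy)benzoic acid F1.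
- 1,1'-Carbonyldiimidazole in THF converts this acid under neutral conditions into [2,4-bis(benzyloxy)-6-(methoxymethoxy)phenyl](1H-imidazol-1-yl)methanone F2.
- Crossed Claisen acylation of the lithium enolate of 10 (LiN(SiMe3)2, two equivalents, THF, −78 °C to rt) with this imidazolide comes back to the route at 11.

Step 1. The iodination may discriminate poorly between the position ortho and the position para to the hydroxyl group, or it may run on to di-iodination. The fallback removes the question by making ring A threefold symmetric. The two ortho oxygens are then told apart by a chelation-controlled ether cleavage after the coupling.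
- It sets out from 1. Benzylation (BnBr, K2CO3, DMF) should give 1,3,5-tris(benzyloxy)benzene F3.
- NIS can iodinate only equivalent positions of this ether and gives 1,3,5-tris(benzyloxy)-2-iodobenzene F4.
- Coupling with 10 and CO under the conditions of step 7 should give 1-[3-(benzyloxy)-4-(methoxymethoxy)phenyl]-2-(methoxymethoxy)-3-[2,4,6-tris(benzyloxy)phenyl]propane-1,3-dione F5.
- MgBr2·OEt2 in toluene–Et2O at 80 °C cleaves one benzyl ether ortho to the C4 carbonyl. The magnesium phenoxide then occupies that carbonyl and spares the second ortho ether. The product is 1-[3-(benzyloxy)-4-(methoxymethoxy)phenyl]-3-[2,4-bis(benzyloxy)-6-hydroxyphenyl]-2-(methoxymethoxy)propane-1,3-dione F6. Any MOM loss at this point is harmless.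
- Methanolic HCl as in step 8 comes back to the route at 14.

Step 9. Sulfation of the hydrogen-bonded 3-OH may stay incomplete, or the 3-sulfate may be lost during purification of the very polar salt. The fallback installs both sulfates as neutral, protected diesters.
- It sets out from 14. 2,2,2-Trichloroethyl chlorosulfate, Et3N and DMAP in THF should give 5,7,3'-tri-O-benzylquercetin 3,4'-bis(2,2,2-trichloroethyl sulfate) F7, which can be purified on silica gel.
- Transfer hydrogenolysis (10% Pd/C, HCO2H–Et3N, MeOH, rt) removes the trichloroethyl and benzyl groups together. This comes back to the route at 16, which goes through the cation exchange of step 10.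

**Further compounds**

F1 | step 7 | 2,4-bis(benzyloxy)-6-(methoxymethoxy)benzoic acid | OC(=O)c1c(OCOC)cc(OCc2ccccc2)cc1OCc1ccccc1
F2 | step 7 | [2,4-bis(benzyloxy)-6-(methoxymethoxy)phenyl](1H-imidazol-1-yl)methanone | O=C(n1ccnc1)c1c(OCOC)cc(OCc2ccccc2)cc1OCc1ccccc1
F3 | step 1 | 1,3,5-tris(benzyloxy)benzene | c1(OCc2ccccc2)cc(OCc2ccccc2)cc(OCc2ccccc2)c1
F4 | step 1 | 1,3,5-tris(benzyloxy)-2-iodobenzene | Ic1c(OCc2ccccc2)cc(OCc2ccccc2)cc1OCc1ccccc1
F5 | step 1 | 1-[3-(benzyloxy)-4-(methoxymethoxy)phenyl]-2-(methoxymethoxy)-3-[2,4,6-tris(benzyloxy)phenyl]propane-1,3-dione (racemic) | O=C(c1c(OCc2ccccc2)cc(OCc2ccccc2)cc1OCc1ccccc1)C(OCOC)C(=O)c1ccc(OCOC)c(OCc2ccccc2)c1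
F6 | step 1 | 1-[3-(benzyloxy)-4-(methoxymethoxy)phenyl]-3-[2,4-bis(benzyloxy)-6-hydroxyphenyl]-2-(methoxymethoxy)propane-1,3-dione (racemic) | O=C(c1c(O)cc(OCc2ccccc2)cc1OCc1ccccc1)C(OCOC)C(=O)c1ccc(OCOC)c(OCc2ccccc2)c1
F7 | step 9 | 5,7,3'-tri-O-benzylquercetin 3,4'-bis(2,2,2-trichloroethyl sulfate) | O=c1c(OS(=O)(=O)OCC(Cl)(Cl)Cl)c(-c2ccc(OS(=O)(=O)OCC(Cl)(Cl)Cl)c(OCc3ccccc3)c2)oc2cc(OCc3ccccc3)cc(OCc3ccccc3)c12
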